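**Strategy.** Ring B is cut back to 3-methylcyclohexenone. With C8 as a ketone, the quaternary C10 is the β-carbon and C9 the α-carbon of an enone (labdane numbering). Everything rests on forming C1–C10 and C9–C11 in one flask. A ligand-controlled, copper-catalysed conjugate addition of the homoprenyl Grignard reagent sets C10, and the C8–C9 magnesium enolate is trapped by methyl vinyl ketone, setting C9 relative to C10. The precursors are three small achiral pieces: the enone, the Grignard reagent and the vinyl ketone. The adduct already holds C1–C13, C16 and C18–C20. Later steps move the carbonyl to C6, close ring A at C4–C5, install both hydroxyls and add C14–C15.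

Key step: step 2

Remark: atom labels follow labdane numbering (ring A C1–C5 and C10, ring B C5–C10, chain C11–C16, C17 on C8, C18/C19 on C4, C20 on C10). The target has the mirror-image (ent) labdane configuration; in ent-names "α" means anti to the C10 methyl. This corresponds to the (S) quaternary centre of 6, so the ligand enantiomer is the one that delivers the alkyl group to the Re face of C3 of 1.

Step 1
Reactants: 2 5-bromo-2-methylpent-2-ene
Product: 3 (4-methylpent-3-en-1-yl)magnesium bromide
Conditions: Mg turnings, I2 (cat.), Et2O, reflux; titrated solution used directly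
Reagents that add atoms: magnesium, [Mg]
Why: Grignard formation by magnesium insertion into the primary C–Br bond; slow addition of the homoallylic bromide keeps Wurtz coupling low, and no stereocentre is involved.

Step 2
Reactants: 1 3-methylcyclohex-2-en-1-one; 3 (4-methylpent-3-en-1-yl)magnesium bromide; 4 methyl vinyl ketone
Product: 6 (2S,3S)-3-methyl-3-(4-methylpent-3-en-1-yl)-2-(3-oxobutyl)cyclohexan-1-one, via bromomagnesium enolate 5 (not isolated)
Conditions: Cu(OTf)2 (3 mol %), 1-mesityl-3-(1-hydroxy-4-methylpentan-2-yl)-4,5-dihydroimidazolium hexafluorophosphate (single enantiomer, 4 mol %), 3 (1.2 equiv), Et2O, 0 °C, slow addition of 1; then 4 (1.3 equiv) added slowly, −78 °C; AcOH, −78 °C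
Reagents that add atoms: none
Why: The Grignard reagent deprotonates the imidazolinium salt and transmetalates to an NHC-bound alkylcopper species, which forms a π-complex with 1, adds oxidatively at C10 to a trivalent-copper intermediate and reductively eliminates to form C1–C10; the resulting C8–C9 bromomagnesium enolate 5 then adds at C9 to the terminal carbon of 4 (bond C9–C11) and is quenched cold. The closest known reaction type is the copper/NHC-catalysed asymmetric conjugate addition of Grignard reagents to 3-substituted cyclohexenones with trapping of the magnesium enolate by a carbon electrophile (tandem conjugate addition–Michael reaction). No ring is closed. C10 is controlled by the chiral NHC ligand (Re-face delivery at C3 of 1, giving S); C9 is controlled by the new quaternary centre, the vinyl ketone approaching anti to the longer homoprenyl chain, which is also the isomer with both chains equatorial. The step needs 1,4- over 1,2-addition (copper catalysis, slow addition of the β-methyl enone), a single enolate regioisomer (the enolate is born at C8–C9 next to a hydrogen-free C10 and is kept at −78 °C) and one Michael addition without polymerization or aldol closure (slow addition of 4 at −78 °C, cold acetic acid quench).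

Step 3
Reactants: 6 (2S,3S)-3-methyl-3-(4-methylpent-3-en-1-yl)-2-(3-oxobutyl)cyclohexan-1-one
Product: 7 (2S,3S)-3-methyl-3-(4-methylpent-3-en-1-yl)-2-[2-(2-methyl-1,3-dioxolan-2-yl)ethyl]cyclohexan-1-one
Conditions: TMSOCH2CH2OTMS (1.2 equiv), TMSOTf (3 mol %), CH2Cl2, −78 to −40 °C; pyridine
Reagents that add atoms: 1,2-bis(trimethylsilyloxy)ethane, C[Si](C)(C)OCCO[Si](C)(C)C
Why: Silyl-triflate-catalysed ketalization with the bis-silyl glycol selects the unhindered methyl ketone C13 over the C8 ketone flanked by C9 and quaternary C10, and the cold aprotic conditions avoid aldol closure of the 1,5-diketone and epimerization at C9.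

Step 4
Reactants: 7 (2S,3S)-3-methyl-3-(4-methylpent-3-en-1-yl)-2-[2-(2-methyl-1,3-dioxolan-2-yl)ethyl]cyclohexan-1-one
Product: 9 5-methyl-5-(4-methylpent-3-en-1-yl)-6-[2-(2-methyl-1,3-dioxolan-2-yl)ethyl]cyclohex-2-en-1-one (the 6-en-8-one), via trimethylsilyl enol ether 8 (not isolated)
Conditions: LiN(i-Pr)2, TMSCl, THF, −78 °C; crude 8, Pd(OAc)2 (1.05 equiv), MeCN, rt
Reagents that add atoms: none
Why: Saegusa–Ito oxidation: kinetic deprotonation takes the C7 methylene rather than the hindered C9–H, and divalent palladium dehydrogenates the silyl enol ether through an oxo-π-allyl species and β-hydride loss from C6, giving the C6=C7 enone without touching C9 or C10.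

Step 5
Reactants: 9 5-methyl-5-(4-methylpent-3-en-1-yl)-6-[2-(2-methyl-1,3-dioxolan-2-yl)ethyl]cyclohex-2-en-1-one
Product: 10 1,5-dimethyl-5-(4-methylpent-3-en-1-yl)-6-[2-(2-methyl-1,3-dioxolan-2-yl)ethyl]cyclohex-2-en-1-ol (both C8 epimers)
Conditions: CH3Li, CeCl3 (anhydrous), THF, −78 °C
Reagents that add atoms: methyllithium, [Li]C
Why: 1,2-Addition of a methylcerium reagent, nucleophilic but barely basic, to the hindered and enolizable enone carbonyl; the new C8 carbinol centre forms as a mixture that does not matter because C8 becomes sp2 in the next step.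

Step 6
Reactants: 10 1,5-dimethyl-5-(4-methylpent-3-en-1-yl)-6-[2-(2-methyl-1,3-dioxolan-2-yl)ethyl]cyclohex-2-en-1-ol
Product: 11 3,5-dimethyl-5-(4-methylpent-3-en-1-yl)-4-[2-(2-methyl-1,3-dioxolan-2-yl)ethyl]cyclohex-2-en-1-one (the monocyclic 8-methyl-7-en-6-one)
Conditions: [C5H5NH][CrO3Cl] (pyridinium chlorochromate), 4 Å molecular sieves, CH2Cl2, rt
Reagents that add atoms: pyridinium chlorochromate, [O-][Cr](=O)(=O)Cl.c1cc[nH+]cc1
Why: Babler–Dauben oxidative transposition: the chromate ester of the tertiary allylic alcohol undergoes a [3,3] shift to C6 and is then oxidized, giving the 8-methyl-7-en-6-one in which C5 is the α′ carbon; the dioxolane and the trisubstituted alkene tolerate the chlorochromate.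

Step 7
Reactants: 11 3,5-dimethyl-5-(4-methylpent-3-en-1-yl)-4-[2-(2-methyl-1,3-dioxolan-2-yl)ethyl]cyclohex-2-en-1-one
Product: 12 5-(4-chloro-4-methylpentyl)-3,5-dimethyl-4-[2-(2-methyl-1,3-dioxolan-2-yl)ethyl]cyclohex-2-en-1-one
Conditions: anhydrous HCl, CH2Cl2, −78 to −40 °C; Et3N quench at −78 °C
Reagents that add atoms: hydrogen chloride, Cl
Why: Markovnikov hydrochlorination: protonation of the trisubstituted alkene at C3 gives the tertiary C4 cation, which chloride captures; the electron-poor enone does not add HCl irreversibly, and the cold amine quench re-closes any opened dioxolane.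

Step 8
Reactants: 12 5-(4-chloro-4-methylpentyl)-3,5-dimethyl-4-[2-(2-methyl-1,3-dioxolan-2-yl)ethyl]cyclohex-2-en-1-one
Product: 15 ent-14,15-dinorlabd-7-ene-6,13-dione 13-(ethylene ketal), via silyl dienol ether 13 (not isolated), via cis-fused enone 14 (not isolated)
Conditions: LiN(i-Pr)2, TMSCl, THF, −78 °C; crude 13, ZnCl2 (20 mol %), CH2Cl2, −20 °C to rt; then NaOMe (cat.), MeOH, rt
Reagents that add atoms: none
Why: Intramolecular α-tert-alkylation of a silyl enol ether (SN1 alkylation of the Reetz type): kinetic α′-deprotonation at C5 gives the cross-conjugated 2-silyloxydiene, the zinc halide ionizes the tertiary chloride reversibly and is too weak to open the dioxolane, C5 attacks the C4 cation to close ring A (cis-fused expected for stereoelectronic reasons), and methoxide then equilibrates C5 through the enolate to the trans-fused ketone, expected to be the more stable one, with H5 anti to the C10 methyl.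

Step 9
Reactants: 15 ent-14,15-dinorlabd-7-ene-6,13-dione 13-(ethylene ketal)
Product: 16 ent-7α,8α-epoxy-14,15-dinorlabdane-6,13-dione 13-(ethylene ketal)
Conditions: H2O2 (30 % aq.), NaOH, MeOH, 0 °C to rt
Reagents that add atoms: hydrogen peroxide, OO
Why: Weitz–Scheffer nucleophilic epoxidation: hydroperoxide adds to C8 on the face opposite the axial C10 methyl and the enolate closes onto oxygen, so the 7,8-epoxide lies anti to C20, which fixes C8.

Step 10
Reactants: 16 ent-7α,8α-epoxy-14,15-dinorlabdane-6,13-dione 13-(ethylene ketal)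
Product: 17 ent-8α-hydroxy-14,15-dinorlabdane-6,13-dione 13-(ethylene ketal)
Conditions: SmI2 (2.5 equiv), THF/MeOH, −90 °C
Reagents that add atoms: none
Why: Single-electron reduction of the α,β-epoxy ketone by SmI2 cleaves the Cα–O bond at C7 and methanol protonates the samarium enolate at low temperature, giving the β-hydroxy ketone with the C8–O bond (and the C8 configuration) intact and without dehydration.

Step 11
Reactants: 17 ent-8α-hydroxy-14,15-dinorlabdane-6,13-dione 13-(ethylene ketal)
Product: 18 ent-6α,8α-dihydroxy-14,15-dinorlabdan-13-one ethylene ketal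
Conditions: Li, NH3(l), THF, −78 °C; NH4Cl
Reagents that add atoms: none
Why: Dissolving-metal reduction of the C6 ketone: the ketyl/carbanion intermediate settles into the more stable arrangement and protonation gives the equatorial C6 alcohol, anti to the axial C10 and C4 methyls and therefore syn to the C8 hydroxyl, whereas hydride reagents would attack the open face and give the axial epimer; the dioxolane is inert.

Step 12
Reactants: 18 ent-6α,8α-dihydroxy-14,15-dinorlabdan-13-one ethylene ketal
Product: 19 ent-6α,8α-dihydroxy-14,15-dinorlabdan-13-one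
Conditions: 1 M aq. HCl, THF, 0 °C to rt
Reagents that add atoms: water, O
Why: Acid-catalysed hydrolysis of the dioxolane under mild aqueous conditions that leave the tertiary C8 alcohol and all stereocentres untouched; the product may sit partly as its 8,13-hemiketal, which opens in the next step.

Step 13
Reactants: 19 ent-6α,8α-dihydroxy-14,15-dinorlabdan-13-one
Product: 20 methyl ent-6α,8α-dihydroxylabd-13E-en-15-oate (the target)
Conditions: (MeO)2P(O)CH2CO2Me (4 equiv), NaH (3.8 equiv), THF, 0 to 50 °C
Reagents that add atoms: trimethyl phosphonoacetate, COC(=O)CP(=O)(OC)OC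
Why: Horner–Wadsworth–Emmons olefination of the methyl ketone with the sodium phosphonate, kept in slight excess over NaH so that no alkoxide forms from the diol and oxa-Michael closure onto the enoate is avoided; the E isomer (ester trans to the C12 chain) is expected to predominate and the Z isomer is removed by chromatography.

**Compound list**

1 | 3-methylcyclohex-2-en-1-one | CC1=CC(=O)CCC1 | starting material
2 | 5-bromo-2-methylpent-2-ene | CC(C)=CCCBr | starting material
3 | (4-methylpent-3-en-1-yl)magnesium bromide | CC(C)=CCC[Mg]Br | intermediate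
4 | methyl vinyl ketone (but-3-en-2-one) | C=CC(C)=O | starting material
5 | bromomagnesium (3S)-3-methyl-3-(4-methylpent-3-en-1-yl)cyclohex-1-en-1-olate (C8–C9 enolate) | Br[Mg]OC1=C[C@](C)(CCC=C(C)C)CCC1 | intermediate (not isolated)
6 | (2S,3S)-3-methyl-3-(4-methylpent-3-en-1-yl)-2-(3-oxobutyl)cyclohexan-1-one; oxobutyl trans to the pentenyl chain | CC(=O)CC[C@H]1[C@](C)(CCC=C(C)C)CCCC1=O | intermediate
7 | (2S,3S)-3-methyl-3-(4-methylpent-3-en-1-yl)-2-[2-(2-methyl-1,3-dioxolan-2-yl)ethyl]cyclohexan-1-one | CC1(CC[C@H]2[C@](C)(CCC=C(C)C)CCCC2=O)OCCO1 | intermediate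
8 | trimethylsilyl enol ether of 7 toward C7 (C7=C8–OSiMe3); C9 and C10 as in 6 | CC1(CC[C@H]2[C@](C)(CCC=C(C)C)CCC=C2O[Si](C)(C)C)OCCO1 | intermediate (not isolated)
9 | 5-methyl-5-(4-methylpent-3-en-1-yl)-6-[2-(2-methyl-1,3-dioxolan-2-yl)ethyl]cyclohex-2-en-1-one (6-en-8-one); C9 and C10 as in 6 | CC1(CC[C@H]2[C@](C)(CCC=C(C)C)CC=CC2=O)OCCO1 | intermediate
10 | 1,5-dimethyl-5-(4-methylpent-3-en-1-yl)-6-[2-(2-methyl-1,3-dioxolan-2-yl)ethyl]cyclohex-2-en-1-ol; both C8 epimers, C9 and C10 as in 6 | CC1(CC[C@H]2[C@](C)(CCC=C(C)C)CC=CC2(C)O)OCCO1 | intermediate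
11 | 3,5-dimethyl-5-(4-methylpent-3-en-1-yl)-4-[2-(2-methyl-1,3-dioxolan-2-yl)ethyl]cyclohex-2-en-1-one (monocyclic 8-methyl-7-en-6-one); C9 and C10 as in 6 | CC1(CC[C@H]2[C@](C)(CCC=C(C)C)CC(=O)C=C2C)OCCO1 | intermediate
12 | 5-(4-chloro-4-methylpentyl)-3,5-dimethyl-4-[2-(2-methyl-1,3-dioxolan-2-yl)ethyl]cyclohex-2-en-1-one; C9 and C10 as in 6 | CC1(CC[C@H]2[C@](C)(CCCC(C)(C)Cl)CC(=O)C=C2C)OCCO1 | intermediate
13 | cross-conjugated trimethylsilyl dienol ether of 12 (C5=C6–OSiMe3, C7=C8) | CC1(CC[C@H]2[C@](C)(CCCC(C)(C)Cl)C=C(O[Si](C)(C)C)C=C2C)OCCO1 | intermediate (not isolated)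
14 | C5 epimer of 15 (cis-fused, H5 syn to the C10 methyl) | CC1(CC[C@H]2[C@]3(C)CCCC(C)(C)[C@@H]3C(=O)C=C2C)OCCO1 | intermediate (not isolated)
15 | ent-14,15-dinorlabd-7-ene-6,13-dione 13-(ethylene ketal); trans-fused, H5 anti and C11 syn to the C10 methyl | CC1(CC[C@H]2[C@]3(C)CCCC(C)(C)[C@H]3C(=O)C=C2C)OCCO1 | intermediate
16 | ent-7α,8α-epoxy-14,15-dinorlabdane-6,13-dione 13-(ethylene ketal); epoxide oxygen anti to the C10 methyl | CC1(CC[C@H]2[C@]3(C)CCCC(C)(C)[C@H]3C(=O)[C@@H]4O[C@]24C)OCCO1 | intermediate
17 | ent-8α-hydroxy-14,15-dinorlabdane-6,13-dione 13-(ethylene ketal); 8-OH anti to the C10 methyl | CC1(CC[C@H]2[C@]3(C)CCCC(C)(C)[C@H]3C(=O)C[C@]2(C)O)OCCO1 | intermediate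
18 | ent-6α,8α-dihydroxy-14,15-dinorlabdan-13-one ethylene ketal; both hydroxyls anti to the C10 methyl | CC1(CC[C@H]2[C@]3(C)CCCC(C)(C)[C@H]3[C@H](O)C[C@]2(C)O)OCCO1 | intermediate
19 | ent-6α,8α-dihydroxy-14,15-dinorlabdan-13-one | CC(=O)CC[C@H]1[C@]2(C)CCCC(C)(C)[C@H]2[C@H](O)C[C@]1(C)O | intermediate
20 | methyl ent-6α,8α-dihydroxylabd-13E-en-15-oate = methyl (2E)-5-[(1S,2S,4R,4aR,8aR)-2,4-dihydroxy-2,5,5,8a-tetramethyldecahydronaphthalen-1-yl]-3-methylpent-2-enoate | COC(=O)/C=C(\C)CC[C@H]1[C@]2(C)CCCC(C)(C)[C@H]2[C@H](O)C[C@]1(C)O | target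

**Step count and risks**

Total steps: 13. Longest linear sequence: 13 (from 2 to 20; 1 and 4 enter at step 2).

Steps most likely to fail:

1. Step 2. The magnesium enolate may start anionic oligomerization of the vinyl ketone, may be protonated by it instead of adding, or may add with poor facial discrimination at C9; the 1,5-diketone may also close by aldol reaction if the quench is not cold. The fallback sets out from 1 and 3 and comes back at 6. The copper-catalysed addition is run as in step 2, but enolate 5 is silylated (TMSCl, Et3N, HMPA, 0 °C) to the isolable trimethylsilyl enol ether F1. A Mukaiyama–Michael addition of F1 to 4 (BF3·OEt2, i-PrOH, MeNO2/CH2Cl2, −78 °C) then gives 6; the alcohol takes up the silyl group and the Lewis-acid-bound vinyl ketone cannot polymerize anionically. If the C9 ratio is poor in either variant, the epimers are separated after step 3 and the unwanted one is re-equilibrated at C9 on ketal 7 with NaOMe in MeOH, where aldol closure is impossible.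

2. Step 8. The zinc halide may ionize the tertiary chloride too slowly, or a Lewis acid strong enough to do so may open the dioxolane and let C5 capture the resulting oxocarbenium ion (bridged ring); the C5 equilibration may also stop short. The fallback sets out from 12 and comes back at 15, exchanging the ketone mask for one that is inert to a strong Lewis acid. The dioxolane of 12 is removed on oxalic-acid-loaded wet silica in CH2Cl2 to give the chloro dione F2. NaBH4 in MeOH at −78 °C reduces only the saturated methyl ketone, not the hindered conjugated one, giving the chloro hydroxy enone F3. LiN(i-Pr)2 (2.2 equiv) with TMSCl silylates the alkoxide and forms the silyloxydiene; TiCl4 in CH2Cl2 at −78 °C effects the classical tert-alkylation; NaOMe in MeOH epimerizes C5 and frees the alcohol, giving the bicyclic hydroxy enone F4. Dess–Martin periodinane gives the bicyclic dione F5, whose unhindered C13 ketone is ketalized as in step 3 to return to 15.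

3. Step 9. Hydroperoxide addition to the hindered β,β-disubstituted enone may be sluggish, leaving time for base-induced deconjugation or epimerization. The fallback sets out from 15 and comes back at 17, replacing steps 9 and 10. Copper-catalysed conjugate borylation (B2pin2, CuCl, NaOt-Bu, xantphos, MeOH, THF) places boron on C8 anti to C20 to give the β-boryl ketone F6. Oxidation with NaBO3·4H2O in THF/H2O converts C–B into C–OH with retention, giving 17.

**Further compounds**

F1 | step 2 | trimethyl{[(3S)-3-methyl-3-(4-methylpent-3-en-1-yl)cyclohex-1-en-1-yl]oxy}silane | C[Si](C)(C)OC1=C[C@](C)(CCC=C(C)C)CCC1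
F2 | step 8 | 5-(4-chloro-4-methylpentyl)-3,5-dimethyl-4-(3-oxobutyl)cyclohex-2-en-1-one (C9 and C10 as in 12) | CC(=O)CC[C@H]1[C@](C)(CCCC(C)(C)Cl)CC(=O)C=C1C
F3 | step 8 | 5-(4-chloro-4-methylpentyl)-4-(3-hydroxybutyl)-3,5-dimethylcyclohex-2-en-1-one (both C13 epimers) | CC(O)CC[C@H]1[C@](C)(CCCC(C)(C)Cl)CC(=O)C=C1C
F4 | step 8 | ent-13-hydroxy-14,15-dinorlabd-7-en-6-one (both C13 epimers, trans-fused) | CC(O)CC[C@H]1[C@]2(C)CCCC(C)(C)[C@H]2C(=O)C=C1C
F5 | step 8 | ent-14,15-dinorlabd-7-ene-6,13-dione | CC(=O)CC[C@H]1[C@]2(C)CCCC(C)(C)[C@H]2C(=O)C=C1C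
F6 | step 9 | ent-8α-(4,4,5,5-tetramethyl-1,3,2-dioxaborolan-2-yl)-14,15-dinorlabdane-6,13-dione 13-(ethylene ketal) | CC1(CC[C@H]2[C@]3(C)CCCC(C)(C)[C@H]3C(=O)C[C@]2(C)B4OC(C)(C)C(C)(C)O4)OCCO1
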